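TBS = tert-butyldimethylsilyl; TBSO = tert-butyldimethylsilyloxy. Locants follow the 3,7-dioxabicyclo[3.3.0]octan-8-one skeleton: C1 is α to the C8 carbonyl, C2 carries the catechol ring, then O3, C4H2, C5, C6 (pyrogallol ring) and O7.

## The problem

The target 19 is a cis-fused furofuranone in which a γ-lactone (C8, O7, C6, C5, C1) and a tetrahydrofuran (C1, C2, O3, C4, C5) share the C1–C5 bond. Four contiguous stereocentres, (1S,2S,5R,6S), must be set; both aryl groups lie on the convex face, so H1/H2 and H5/H6 are trans. C6, once available as one enantiomer, is adjacent to C5 and can direct it, and C1 follows C5 because only the cis fusion is free of strain. C2 is the awkward centre: any reagent that forms its C–H bond approaches from the convex face and leaves the aryl group endo. The catechol and pyrogallol hydroxyls are easily oxidised, above all as phenoxides, and must stay masked until a last step that is neither basic nor oxidising. Both benzylic C–O bonds (C2–O3 and C6–O7) ionise under acid, are open to hydrogenolysis, and with a free para hydroxyl can leave through quinone methides; the lactone adds sensitivity to base. The enabling feature is that O3, C2 and C1 are the oxygen, carbonyl carbon and α-carbon of an aroylacetic acid whose carboxyl carbon C8 is esterified by O7 of a 1-arylallyl alcohol, C5–C4 being the former vinyl group. A keto carbenoid at C1 can therefore add across that vinyl group in a formal (3+2) sense and close both rings from an acyclic ester.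

## Retrosynthesis

**19 from 18.** The five O–H bonds are traced back to O–Si bonds. Silyl ethers are preferred to benzyl ethers, whose hydrogenolysis would endanger C6–O7 and C2–O3, and to methyl ethers, whose cleavage needs boron halides that ionise both benzylic positions. The forward step must release five phenols without ever forming a phenoxide.

**18 from 17 and 16.** The C2 configuration is traced to its epimer 17, and the C1–H and C2–H bonds of 17 to the C1=C2 enol ether 16. Syn hydrogenation can only give 17 (aryl endo), so the plan accepts that outcome and corrects C2 by reversible ionisation of C2–O3. Catalytic hydrogenation is preferred to silane and acid, which would reduce any ionised benzylic position irreversibly. Compound 16 has two stereocentres instead of four. The forward steps require face-selective hydrogen delivery and an equilibrium that favours the exo-aryl isomer; the latter is the weakest assumption of the plan.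

**16 from 13.** O3–C4 and C1–C5 are cut. In the forward sense the carbene from 13 forms C1–C5 and a transient C1–C4 bond (cyclopropane 14). Iodide cleaves C1–C4 again (enolate 15) and the ketone oxygen closes O3–C4. This cut removes both rings and one stereocentre at once and leaves an acyclic ester with a single stereocentre, which no neighbouring disconnection of one ring can match. The forward reaction needs face selectivity at the vinyl group and ring opening at the methylene carbon.

**13 from 12, and 12 from 10 and 5.** The C=N2 bond is removed (diazo transfer to the active methylene of 12), then the ester bond C8–O7 is cut to alcohol 5 and aroylketene 11, released from acyl Meldrum's acid 10. Acylketene trapping acylates a secondary alcohol without touching its stereocentre and without a coupling reagent. The two halves are now independent aromatic building blocks.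

**10 from 8 and 9, and 8 from 6.** The C–C bond between the aroyl carbon and Meldrum's acid 9 is cut to 3,4-bis(TBSO)benzoic acid 8, made from 3,4-dihydroxybenzoic acid 6 through the silyl ester 7. Only standard acylation and silylation are required.

**5 from 4, 4 from 2 and 3, and 2 from 1.** The (S)-alcohol 5 is the slow-reacting enantiomer of racemate 4 in lipase acylation. Compound 4 is cut at the carbinol–vinyl bond to aldehyde 2 and vinylmagnesium bromide 3, and 2 is the silyl ether of 3,4,5-trihydroxybenzaldehyde 1. A resolution costs half the material, but it falls on the second intermediate of the route and gives the one stereocentre from which all others derive.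

## Roads not taken

**Alternative 1:** Three-component coupling on a chiral butenolide.
- Cut: C6–C5 and C1–C2, around (5R)-5-(l-menthyloxy)furan-2(5H)-one A1.
- Forward: the 2-lithio derivative of dithiane A2 adds to the β-carbon of A1 anti to the menthyloxy group, and the lactone enolate is trapped by aldehyde A3 to give adduct A4.
- Merits: two C–C bonds in one flask, high convergence, and absolute configuration from an inexpensive auxiliary without the material loss of a resolution. In that respect this road is better than the chosen one.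
- Weak points: no ring of the target is closed. The lactone of A4 is the wrong one, since its ring oxygen sits on the future C4. The dithiane must be unmasked in the presence of electron-rich silyloxy arenes and the resulting ketone reduced with control at C6. The lactone must then be transposed to O7, the acetal carbon reduced to C4H2, and the furan closed at a carbinol of undefined configuration. This means at least six further steps, with C2 and C6 still open.
- Comparison: the chosen plan offers both rings and C5 in the key step and three steps from there to 19.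

**Alternative 2:** Palladium-catalysed (3+2) cycloaddition.
- Cut: O3–C2 and C1–C5.
- Forward: Pd2(dba)3 with a chiral bisphosphine opens 2-vinyloxirane A5 to an alkoxide-bearing π-allyl complex. This adds through oxygen to arylidene malonate A6 and is closed by the malonate carbon, giving tetrahydrofuran A7.
- Merits: catalytic, enantioselective, and the aryl group at C2 is set trans to the C5 substituent in the ring-forming step. This is exactly the relationship the chosen plan can only reach by equilibration, so here this road is clearly better.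
- Weak points: A7 lacks the lactone, C6 and the whole pyrogallol ring. The vinyl group must be cleaved to an aldehyde, a tris-silyloxyaryl metal added with uncertain control at C6, the lactone closed onto one of two ester groups, and the other ester removed under hot dealkoxycarbonylation conditions that aryl silyl ethers tolerate poorly. The oxa-Michael half of the cycloaddition is also reversible.
- Comparison: the chosen plan has every carbon in place after the key step and forms no C–C bond late.

**Alternative 3:** Oxidative radical cyclisation and lactonisation.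
- Cut: C1–C5 and O7–C6.
- Forward: Mn(OAc)3 with Cu(OAc)2 oxidises malonate A8 to a C1 radical that cyclises onto the cinnamyl alkene. The benzylic radical at C6 is oxidised to the cation and captured by a tert-butyl ester, giving A9.
- Merits: like the chosen plan it closes both rings in one step. C2 is already present and acts as the controlling centre, so no correction at C2 is needed, and only ester removal and desilylation remain. On both counts it equals or beats the chosen plan.
- Weak points: the single stereocentre of A8 is a benzylic ether β to a malonate, i.e. an oxa-Michael adduct that can revert under the warm acidic conditions of the oxidation, and there is no dependable enantioselective entry to it. Induction from C2 to C5 runs across the ether oxygen. One-electron oxidants and a benzylic cation are generated beside five silyloxy arene positions.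
- Comparison: the chosen plan has a configurationally secure stereocentre from a resolved alcohol and a neutral key step.

Key step: step 8

Assumption: the stereodescriptors of the target are read as (1S,2S,5R,6S), which places both aryl groups on the convex face of the cis-fused bicycle (H1/H2 trans, H5/H6 trans).

## Route

Step 1
Reactants: 1 3,4,5-trihydroxybenzaldehyde
Product: 2 3,4,5-tris(TBSO)benzaldehyde
Conditions: TBSCl, imidazole, DMF, 0 °C to rt
Reagents that add atoms: tert-butyldimethylsilyl chloride, CC(C)(C)[Si](C)(C)Cl
Why: Imidazole-assisted silylation of phenols; the aldehyde is untouched and the bulky aryl silyl ethers tolerate the Grignard, carbene, Lewis acid and hydrogenation conditions that follow.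

Step 2
Reactants: 2 3,4,5-tris(TBSO)benzaldehyde; 3 vinylmagnesium bromide
Product: 4 rac-1-[3,4,5-tris(TBSO)phenyl]prop-2-en-1-ol
Conditions: CH2=CHMgBr, THF, −78 to 0 °C; aq. NH4Cl
Reagents that add atoms: none
Why: 1,2-Addition of a vinyl Grignard reagent to an aromatic aldehyde; aryl silyl ethers are inert at low temperature and the carbinol centre forms as a racemate.

Step 3
Reactants: 4 rac-1-[3,4,5-tris(TBSO)phenyl]prop-2-en-1-ol
Product: 5 (S)-1-[3,4,5-tris(TBSO)phenyl]prop-2-en-1-ol
Conditions: Novozym 435 (immobilised Candida antarctica lipase B), vinyl acetate, MTBE, 35 °C, stopped just past half conversion; chromatography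
Reagents that add atoms: none
Why: Lipase-catalysed kinetic resolution by irreversible transesterification; by the Kazlauskas rule (aryl large, vinyl medium) the enzyme acylates the (R)-enantiomer, so the (S)-alcohol, the future C6 centre, should be recovered in high enantiomeric purity.

Step 4
Reactants: 6 3,4-dihydroxybenzoic acid
Product: 8 3,4-bis(TBSO)benzoic acid, via silyl ester 7 (not isolated)
Conditions: TBSCl, imidazole, DMF, rt; then AcOH/THF/H2O (3:1:1), rt
Reagents that add atoms: tert-butyldimethylsilyl chloride, CC(C)(C)[Si](C)(C)Cl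
Why: Exhaustive silylation followed by selective solvolysis of the labile silyl ester; aryl silyl ethers survive aqueous acetic acid.

Step 5
Reactants: 8 3,4-bis(TBSO)benzoic acid; 9 Meldrum's acid
Product: 10 5-{[3,4-bis(TBSO)phenyl](hydroxy)methylidene}-2,2-dimethyl-1,3-dioxane-4,6-dione
Conditions: DCC, DMAP, CH2Cl2, 0 °C to rt; cold aq. KHSO4 wash
Reagents that add atoms: none
Why: Carbodiimide-mediated C-acylation of Meldrum's acid (Oikawa–Yonemitsu procedure), giving the enolised acyl Meldrum's acid as a storable acylketene precursor.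

Step 6
Reactants: 10 5-{[3,4-bis(TBSO)phenyl](hydroxy)methylidene}-2,2-dimethyl-1,3-dioxane-4,6-dione; 5 (S)-1-[3,4,5-tris(TBSO)phenyl]prop-2-en-1-ol
Product: 12 (S)-1-[3,4,5-tris(TBSO)phenyl]prop-2-enyl 3-[3,4-bis(TBSO)phenyl]-3-oxopropanoate, via aroylketene 11 (not isolated)
Conditions: toluene, 90 °C (10 in slight excess)
Reagents that add atoms: none
Why: Thermal cycloreversion of the acyl Meldrum's acid releases acetone and CO2, and the aroylketene is trapped at the oxygen of the secondary alcohol; no bond to the stereocentre is broken, and the non-polar medium disfavours ionisation of the benzylic allylic C–O bond.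

Step 7
Reactants: 12 (S)-1-[3,4,5-tris(TBSO)phenyl]prop-2-enyl 3-[3,4-bis(TBSO)phenyl]-3-oxopropanoate
Product: 13 (S)-1-[3,4,5-tris(TBSO)phenyl]prop-2-enyl 2-diazo-3-[3,4-bis(TBSO)phenyl]-3-oxopropanoate
Conditions: p-ABSA, Et3N, MeCN, 0 °C to rt
Reagents that add atoms: 4-acetamidobenzenesulfonyl azide (p-ABSA), CC(=O)Nc1ccc(cc1)S(=O)(=O)N=[N+]=[N-]
Why: Regitz diazo transfer to the doubly activated methylene group, which is acidic enough for triethylamine; allylic ester and silyl ethers are inert.

Step 8
Reactants: 13 (S)-1-[3,4,5-tris(TBSO)phenyl]prop-2-enyl 2-diazo-3-[3,4-bis(TBSO)phenyl]-3-oxopropanoate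
Product: 16 (5R,6S)-2-[3,4-bis(TBSO)phenyl]-6-[3,4,5-tris(TBSO)phenyl]-3,7-dioxabicyclo[3.3.0]oct-1-en-8-one, via cyclopropane lactone 14 (not isolated), via iodomethyl enolate 15 (not isolated)
Conditions: Rh2(OAc)4 (1 mol%), ClCH2CH2Cl, 60 °C, slow addition of 13; then MgI2 (30 mol%, in THF), 65 °C
Reagents that add atoms: none
Why: Proposed new method: each half is known separately, namely the Rh2(OAc)4-catalysed intramolecular cyclopropanation of allyl 2-diazo-3-oxo esters and the iodide-promoted Cloke–Wilson rearrangement of acyl cyclopropanes to 4,5-dihydrofurans, but their union in one flask on a lactone-fused cyclopropane has not been shown. Loss of N2 from 13 at the dirhodium centre gives an electrophilic carbene that adds to the pendant vinyl group in a concerted asynchronous [2+1] step, closing the γ-lactone (C1–C5, the carbene carbon reaching the inner alkene carbon through a five-membered exo-type arrangement of the ester tether) together with the cyclopropane (C1–C4) to give 14. MgI2 then binds the ketone and lactone carbonyl groups of 14, iodide opens the doubly activated cyclopropane by SN2 attack at the unsubstituted carbon C4 (homoconjugate addition, C1–C4 cleaved), and the ketone oxygen of enolate 15 displaces iodide from C4 in a 5-exo-tet O-alkylation that closes the dihydrofuran (O3–C4) and frees iodide for the next turnover. The one lasting new stereocentre, C5, is set in the carbene addition by the C6 centre: the transition state that keeps the C6 aryl group pseudo-equatorial on the forming lactone, anti to the developing cyclopropane methylene, leads to the (5R) isomer from the (6S) ester, while C1 of 14 is held cis by the ring fusion and becomes trigonal again in 16. The step needs face selectivity at the vinyl group (supplied by the allylic aryl group; the minor C5 epimer is a diastereomer and is removed by chromatography of 16 before any acid is used), selectivity of the carbene for the alkene over the hindered arenes (the alkene is the only π bond within reach of a five-membered closure), opening at primary C4 and not at C5 or benzylic C6 (SN2 preference and chelate activation of the C1–C4 bond), and O- over C-alkylation of 15 (C-alkylation only regenerates 14, the lactone oxygen cannot close because a bridgehead alkene would result, and release of cyclopropane strain makes O-alkylation the irreversible exit).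

Step 9
Reactants: 16 (5R,6S)-2-[3,4-bis(TBSO)phenyl]-6-[3,4,5-tris(TBSO)phenyl]-3,7-dioxabicyclo[3.3.0]oct-1-en-8-one
Product: 17 (1S,2R,5R,6S)-2-[3,4-bis(TBSO)phenyl]-6-[3,4,5-tris(TBSO)phenyl]-3,7-dioxabicyclo[3.3.0]octan-8-one
Conditions: H2 (5 bar), 5% Rh/Al2O3, EtOAc, rt
Reagents that add atoms: none
Why: Heterogeneous syn hydrogenation of the 2-aryl-4,5-dihydrofuran-3-carboxylate unit from the face of H5 (the other face would give a trans-fused bicycle), which sets C1 correctly and C2 with the aryl group endo; rhodium on alumina is chosen over palladium to spare the two benzylic C–O bonds.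

Step 10
Reactants: 17 (1S,2R,5R,6S)-2-[3,4-bis(TBSO)phenyl]-6-[3,4,5-tris(TBSO)phenyl]-3,7-dioxabicyclo[3.3.0]octan-8-one
Product: 18 (1S,2S,5R,6S)-2-[3,4-bis(TBSO)phenyl]-6-[3,4,5-tris(TBSO)phenyl]-3,7-dioxabicyclo[3.3.0]octan-8-one
Conditions: Me3SiOTf (10 mol%), CH2Cl2, −20 to 0 °C; Et3N quench; chromatography, recovered 17 resubmitted
Reagents that add atoms: none
Why: Acid-catalysed epimerisation of a benzylic ether carbon, the reaction that interconverts endo- and exo-aryl furofuran lignans: reversible ionisation of C2–O3 gives a benzylic cation stabilised by the para silyloxy group, and reclosure can place the aryl group on the convex face, away from C8. C1 and C5 are not touched, and C6, should it ionise as well, recloses to the same trans lactone; the exo isomer 18 is expected, though not proven, to predominate at equilibrium.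

Step 11
Reactants: 18 (1S,2S,5R,6S)-2-[3,4-bis(TBSO)phenyl]-6-[3,4,5-tris(TBSO)phenyl]-3,7-dioxabicyclo[3.3.0]octan-8-one
Product: 19 (1S,2S,5R,6S)-2-(3,4-dihydroxyphenyl)-6-(3,4,5-trihydroxyphenyl)-3,7-dioxabicyclo[3.3.0]octan-8-one
Conditions: Et3N·3HF (excess), THF, rt, argon; Sephadex LH-20
Reagents that add atoms: none
Why: Fluoride cleavage of the five aryl silyl ethers in a slightly acidic, non-nucleophilic medium, so that no phenoxide forms that could be oxidised, open the lactone or expel a benzylic oxygen through a quinone methide.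

## Compound list

1 | 3,4,5-trihydroxybenzaldehyde | O=Cc1cc(O)c(O)c(O)c1 | starting material
2 | 3,4,5-tris(TBSO)benzaldehyde | O=Cc1cc(O[Si](C)(C)C(C)(C)C)c(O[Si](C)(C)C(C)(C)C)c(O[Si](C)(C)C(C)(C)C)c1 | intermediate
3 | vinylmagnesium bromide | C=C[Mg]Br | starting material
4 | rac-1-[3,4,5-tris(TBSO)phenyl]prop-2-en-1-ol | OC(c1cc(O[Si](C)(C)C(C)(C)C)c(O[Si](C)(C)C(C)(C)C)c(O[Si](C)(C)C(C)(C)C)c1)C=C | intermediate
5 | (S)-1-[3,4,5-tris(TBSO)phenyl]prop-2-en-1-ol | O[C@H](c1cc(O[Si](C)(C)C(C)(C)C)c(O[Si](C)(C)C(C)(C)C)c(O[Si](C)(C)C(C)(C)C)c1)C=C | intermediate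
6 | 3,4-dihydroxybenzoic acid | O=C(O)c1ccc(O)c(O)c1 | starting material
7 | tert-butyldimethylsilyl 3,4-bis(TBSO)benzoate | CC(C)(C)[Si](C)(C)OC(=O)c1ccc(O[Si](C)(C)C(C)(C)C)c(O[Si](C)(C)C(C)(C)C)c1 | intermediate (not isolated)
8 | 3,4-bis(TBSO)benzoic acid | O=C(O)c1ccc(O[Si](C)(C)C(C)(C)C)c(O[Si](C)(C)C(C)(C)C)c1 | intermediate
9 | Meldrum's acid (2,2-dimethyl-1,3-dioxane-4,6-dione) | CC1(C)OC(=O)CC(=O)O1 | starting material
10 | 5-{[3,4-bis(TBSO)phenyl](hydroxy)methylidene}-2,2-dimethyl-1,3-dioxane-4,6-dione | CC1(C)OC(=O)C(=C(O)c2ccc(O[Si](C)(C)C(C)(C)C)c(O[Si](C)(C)C(C)(C)C)c2)C(=O)O1 | intermediate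
11 | [3,4-bis(TBSO)benzoyl]ketene | O=C=CC(=O)c1ccc(O[Si](C)(C)C(C)(C)C)c(O[Si](C)(C)C(C)(C)C)c1 | intermediate (not isolated)
12 | (S)-1-[3,4,5-tris(TBSO)phenyl]prop-2-enyl 3-[3,4-bis(TBSO)phenyl]-3-oxopropanoate | O=C(CC(=O)O[C@H](c1cc(O[Si](C)(C)C(C)(C)C)c(O[Si](C)(C)C(C)(C)C)c(O[Si](C)(C)C(C)(C)C)c1)C=C)c2ccc(O[Si](C)(C)C(C)(C)C)c(O[Si](C)(C)C(C)(C)C)c2 | intermediate
13 | (S)-1-[3,4,5-tris(TBSO)phenyl]prop-2-enyl 2-diazo-3-[3,4-bis(TBSO)phenyl]-3-oxopropanoate | O=C(c3ccc(O[Si](C)(C)C(C)(C)C)c(O[Si](C)(C)C(C)(C)C)c3)C(=[N+]=[N-])C(=O)O[C@H](c2cc(O[Si](C)(C)C(C)(C)C)c(O[Si](C)(C)C(C)(C)C)c(O[Si](C)(C)C(C)(C)C)c2)C=C | intermediate (key-step precursor)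
14 | (1R,4S,5S)-1-[3,4-bis(TBSO)benzoyl]-4-[3,4,5-tris(TBSO)phenyl]-3-oxabicyclo[3.1.0]hexan-2-one (aryl trans to the cyclopropane CH2) | O=C1O[C@H](c2cc(O[Si](C)(C)C(C)(C)C)c(O[Si](C)(C)C(C)(C)C)c(O[Si](C)(C)C(C)(C)C)c2)[C@H]2C[C@@]12C(=O)c3ccc(O[Si](C)(C)C(C)(C)C)c(O[Si](C)(C)C(C)(C)C)c3 | intermediate (not isolated)
15 | iodomagnesium enolate of (4S,5S)-3-[3,4-bis(TBSO)benzoyl]-4-(iodomethyl)-5-[3,4,5-tris(TBSO)phenyl]oxolan-2-one | O=C1O[C@H](c2cc(O[Si](C)(C)C(C)(C)C)c(O[Si](C)(C)C(C)(C)C)c(O[Si](C)(C)C(C)(C)C)c2)[C@@H](CI)C1=C(O[Mg]I)c3ccc(O[Si](C)(C)C(C)(C)C)c(O[Si](C)(C)C(C)(C)C)c3 | intermediate (not isolated)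
16 | (5R,6S)-2-[3,4-bis(TBSO)phenyl]-6-[3,4,5-tris(TBSO)phenyl]-3,7-dioxabicyclo[3.3.0]oct-1-en-8-one | O=C1O[C@H](c2cc(O[Si](C)(C)C(C)(C)C)c(O[Si](C)(C)C(C)(C)C)c(O[Si](C)(C)C(C)(C)C)c2)[C@H]2COC(c3ccc(O[Si](C)(C)C(C)(C)C)c(O[Si](C)(C)C(C)(C)C)c3)=C12 | intermediate (key-step product)
17 | (1S,2R,5R,6S)-2-[3,4-bis(TBSO)phenyl]-6-[3,4,5-tris(TBSO)phenyl]-3,7-dioxabicyclo[3.3.0]octan-8-one (C2 aryl endo) | O=C1O[C@H](c2cc(O[Si](C)(C)C(C)(C)C)c(O[Si](C)(C)C(C)(C)C)c(O[Si](C)(C)C(C)(C)C)c2)[C@H]2CO[C@@H](c3ccc(O[Si](C)(C)C(C)(C)C)c(O[Si](C)(C)C(C)(C)C)c3)[C@@H]12 | intermediate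
18 | (1S,2S,5R,6S)-2-[3,4-bis(TBSO)phenyl]-6-[3,4,5-tris(TBSO)phenyl]-3,7-dioxabicyclo[3.3.0]octan-8-one (both aryl groups exo) | O=C1O[C@H](c2cc(O[Si](C)(C)C(C)(C)C)c(O[Si](C)(C)C(C)(C)C)c(O[Si](C)(C)C(C)(C)C)c2)[C@H]2CO[C@H](c3ccc(O[Si](C)(C)C(C)(C)C)c(O[Si](C)(C)C(C)(C)C)c3)[C@@H]12 | intermediate
19 | (1S,2S,5R,6S)-2-(3,4-dihydroxyphenyl)-6-(3,4,5-trihydroxyphenyl)-3,7-dioxabicyclo[3.3.0]octan-8-one | O=C1O[C@H](c2cc(O)c(O)c(O)c2)[C@H]2CO[C@H](c3ccc(O)c(O)c3)[C@@H]12 | target

## Step count and least certain steps

Total: 11 steps. Longest linear sequence: 9 steps (steps 1, 2, 3, 6, 7, 8, 9, 10, 11).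

**Step 8 (key step).**
- What may go wrong: poor facial selectivity of the carbene addition, because only the allylic aryl group distinguishes the two faces of the vinyl group. The ring expansion may stall because magnesium holds the keto-enolate in the chelated geometry, with the ketone oxygen turned away from C4. Iodide may also attack benzylic C6, and silyl groups may be lost on prolonged heating with the Lewis acid.
- Fallback (known chemistry, from 12 back to 16): the diazo compound is avoided. Oxidative radical cyclisation of the allylic β-keto ester 12 with Mn(OAc)3·2H2O and Cu(OAc)2 in AcOH, a reaction established for this ester class, should give the same cyclopropane 14, now isolated. Lewis-acid-catalysed homoconjugate addition of acetic acid (Sc(OTf)3, AcOH) then opens 14 at the methylene carbon to the acetoxymethyl keto lactone F1. Acidic methanolysis (p-TsOH, MeOH) frees the hydroxymethyl keto lactone F2, which closes onto the ketone and loses water (p-TsOH, toluene, molecular sieves) to give 16. In this variant O3 comes from acetic acid and not from the ketone.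

**Step 10.**
- What may go wrong: the equilibrium may favour the exo isomer too weakly; furofurans without the carbonyl group show only a small exo preference. Competing ionisation of C6–O7 or slow ionisation next to the electron-poor C1 are further risks.
- Fallback (from 17 back to 19): 17 is desilylated with Et3N·3HF to the 2-epi pentaphenol F3. With the para hydroxyl free, C2–O3 opens reversibly through a quinone methide in dilute acid (aqueous dioxane, trace HCl, argon), and reclosure by the hydroxymethyl group gives 19, separated on reversed phase.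

**Step 9.**
- What may go wrong: slow uptake of hydrogen at the hindered tetrasubstituted push–pull alkene, or hydrogenolysis of a benzylic C–O bond under forcing conditions.
- Fallback (from 16 back to 17): ionic hydrogenation with Et3SiH and CF3CO2H in CH2Cl2 at −20 °C. Protonation at C1 on the convex face and hydride transfer to the C2 oxocarbenium ion from the same face lead to the same isomer 17. The reaction is stopped early so that the product is not ionised and reduced further. No new compound is made (F0).

**Step 3.**
- What may go wrong: slow or poorly selective acylation, because the tris-silyloxyaryl group is far larger than the substituents on which the enzyme's selectivity rule rests.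
- Fallback (from 4 back to 5): Sharpless kinetic resolution with Ti(OiPr)4, L-(+)-diisopropyl tartrate and t-BuOOH (CH2Cl2, −20 °C, 4 Å molecular sieves). The (R)-enantiomer is epoxidised faster to the erythro epoxy alcohol F4 and the (S)-alcohol 5 is recovered.

**Step 6.**
- What may go wrong: ionisation of the benzylic allylic alcohol by the strongly acidic acyl Meldrum's acid at 90 °C, leading to loss of enantiomeric purity or allylic transposition.
- Fallback (from 10 back to 12): 10 is heated with 2-methylpropane-2-thiol to give the S-tert-butyl β-keto thioester F5. This acylates 5 at room temperature under neutral conditions on activation with AgOCOCF3 in THF.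

**Step 11.**
- What may go wrong: incomplete cleavage of the central, doubly flanked silyl ether of the pyrogallol ring, or air oxidation of the free pentaphenol during isolation.
- Fallback (from 18 back to 19): after treatment with Et3N·3HF the crude phenol is acetylated in the same flask (Ac2O, pyridine) to the pentaacetate F6, which is stable on silica. Neutral deacetylation (NH4OAc, aqueous MeOH, argon) then gives 19.

## Further compounds

F1 | step 8 | (4R,5S)-4-(acetoxymethyl)-3-[3,4-bis(TBSO)benzoyl]-5-[3,4,5-tris(TBSO)phenyl]oxolan-2-one (C3 labile) | O=C1O[C@H](c2cc(O[Si](C)(C)C(C)(C)C)c(O[Si](C)(C)C(C)(C)C)c(O[Si](C)(C)C(C)(C)C)c2)[C@@H](COC(C)=O)C1C(=O)c3ccc(O[Si](C)(C)C(C)(C)C)c(O[Si](C)(C)C(C)(C)C)c3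
F2 | step 8 | (4R,5S)-3-[3,4-bis(TBSO)benzoyl]-4-(hydroxymethyl)-5-[3,4,5-tris(TBSO)phenyl]oxolan-2-one (C3 labile) | O=C1O[C@H](c2cc(O[Si](C)(C)C(C)(C)C)c(O[Si](C)(C)C(C)(C)C)c(O[Si](C)(C)C(C)(C)C)c2)[C@@H](CO)C1C(=O)c3ccc(O[Si](C)(C)C(C)(C)C)c(O[Si](C)(C)C(C)(C)C)c3
F3 | step 10 | (1S,2R,5R,6S)-2-(3,4-dihydroxyphenyl)-6-(3,4,5-trihydroxyphenyl)-3,7-dioxabicyclo[3.3.0]octan-8-one | O=C1O[C@H](c2cc(O)c(O)c(O)c2)[C@H]2CO[C@@H](c3ccc(O)c(O)c3)[C@@H]12
F0 | step 9 | none | none
F4 | step 3 | (S)-[(R)-oxiran-2-yl][3,4,5-tris(TBSO)phenyl]methanol (erythro) | O[C@@H](c1cc(O[Si](C)(C)C(C)(C)C)c(O[Si](C)(C)C(C)(C)C)c(O[Si](C)(C)C(C)(C)C)c1)[C@H]1CO1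
F5 | step 6 | S-tert-butyl 3-[3,4-bis(TBSO)phenyl]-3-oxopropanethioate | CC(C)(C)SC(=O)CC(=O)c1ccc(O[Si](C)(C)C(C)(C)C)c(O[Si](C)(C)C(C)(C)C)c1
F6 | step 11 | (1S,2S,5R,6S)-2-(3,4-diacetoxyphenyl)-6-(3,4,5-triacetoxyphenyl)-3,7-dioxabicyclo[3.3.0]octan-8-one | O=C1O[C@H](c2cc(OC(C)=O)c(OC(C)=O)c(OC(C)=O)c2)[C@H]2CO[C@H](c3ccc(OC(C)=O)c(OC(C)=O)c3)[C@@H]12
A1 | alternative 1 | (5R)-5-(l-menthyloxy)furan-2(5H)-one | O=C1O[C@@H](O[C@@H]2C[C@H](C)CC[C@H]2C(C)C)C=C1
A2 | alternative 1 | 2-[3,4,5-tris(TBSO)phenyl]-1,3-dithiane | S1CCCSC1c2cc(O[Si](C)(C)C(C)(C)C)c(O[Si](C)(C)C(C)(C)C)c(O[Si](C)(C)C(C)(C)C)c2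
A3 | alternative 1 | 3,4-bis(TBSO)benzaldehyde | O=Cc1ccc(O[Si](C)(C)C(C)(C)C)c(O[Si](C)(C)C(C)(C)C)c1
A4 | alternative 1 | trans,trans-3-{[3,4-bis(TBSO)phenyl](hydroxy)methyl}-4-{2-[3,4,5-tris(TBSO)phenyl]-1,3-dithian-2-yl}-5-(l-menthyloxy)oxolan-2-one (carbinol centre open) | O=C1O[C@@H](O[C@@H]4C[C@H](C)CC[C@H]4C(C)C)[C@H](C5(c2cc(O[Si](C)(C)C(C)(C)C)c(O[Si](C)(C)C(C)(C)C)c(O[Si](C)(C)C(C)(C)C)c2)SCCCS5)[C@H]1C(O)c3ccc(O[Si](C)(C)C(C)(C)C)c(O[Si](C)(C)C(C)(C)C)c3
A5 | alternative 2 | 2-vinyloxirane (racemic) | C=CC1CO1
A6 | alternative 2 | dimethyl 2-[3,4-bis(TBSO)benzylidene]malonate | COC(=O)C(=Cc1ccc(O[Si](C)(C)C(C)(C)C)c(O[Si](C)(C)C(C)(C)C)c1)C(=O)OC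
A7 | alternative 2 | dimethyl (2R,4R)-2-[3,4-bis(TBSO)phenyl]-4-vinyloxolane-3,3-dicarboxylate (2,4-trans) | C=C[C@H]1CO[C@H](c3ccc(O[Si](C)(C)C(C)(C)C)c(O[Si](C)(C)C(C)(C)C)c3)C1(C(=O)OC)C(=O)OC
A8 | alternative 3 | di-tert-butyl 2-{(S)-[3,4-bis(TBSO)phenyl][(E)-3-(3,4,5-tris(TBSO)phenyl)prop-2-enyloxy]methyl}malonate | CC(C)(C)OC(=O)C(C(=O)OC(C)(C)C)[C@H](OC/C=C/c1cc(O[Si](C)(C)C(C)(C)C)c(O[Si](C)(C)C(C)(C)C)c(O[Si](C)(C)C(C)(C)C)c1)c2ccc(O[Si](C)(C)C(C)(C)C)c(O[Si](C)(C)C(C)(C)C)c2
A9 | alternative 3 | 1-(tert-butoxycarbonyl) derivative of 18 | O=C1O[C@H](c2cc(O[Si](C)(C)C(C)(C)C)c(O[Si](C)(C)C(C)(C)C)c(O[Si](C)(C)C(C)(C)C)c2)[C@H]2CO[C@H](c3ccc(O[Si](C)(C)C(C)(C)C)c(O[Si](C)(C)C(C)(C)C)c3)[C@@]12C(=O)OC(C)(C)C
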